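## Retrosynthetic overview

1. The γ-lactone is closed last: C8–C17 by a SmI2 Reformatsky reaction of a C7 2-bromopropionate onto a C8 ketone. The 11,20-epoxide comes from an exocyclic C11=C20 alkene just before.
2. The C2 and C14 acetoxy carbinols come from a 2,14-dione (bulky hydride at C14, then hydroxyl-directed reduction at C2).
3. Key disconnection C1–C10: transannular Mn(III)/Cu(II) oxidative radical cyclisation of a 14-membered 2-methyl-1,3-diketone. Its C1 radical is C2-symmetric, so one event forms the cyclohexane and the ten-membered ring and leaves C11=C20.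
4. The 14-membered ring comes from a bis(vinyl iodide) diketone and 2,2-dimethoxymalonaldehyde by a double asymmetric Nozaki–Hiyama–Kishi (NHK) coupling (sets C7 and C9). Both Z-alkenes come from Cu-catalysed carbomagnesiation of propargyl alcohol.
5. Ring order: 14-membered carbocycle → cyclohexane + ten-membered ring (simultaneously) → epoxide → γ-lactone.

Assumption: 2,2-dimethoxypropane-1,3-diol is bought as the commercial dimethyl-ketal-protected form of dihydroxyacetone, and the NHK ligand antipode is the one that delivers the (S,S)-diol.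

Briarane numbering is used for bicyclic compounds: C1 (quaternary, Me-15), C2–C9 (ten-membered ring), C10, C11 (bearing C20), C12–C14 (six-membered ring), Me-16 on C5, C17(Me-18)–C19 (lactone). Compounds 10–18 lack or are building C17–C19.

## Route

**Step 1**
Reactants: 1 prop-2-yn-1-ol
Product: 2 (Z)-3-iodo-2-methylprop-2-en-1-ol
Conditions: MeMgBr (2.5 equiv), CuI (10 mol %), THF, −10 °C → rt; then I2, −10 °C
Reagents that add atoms: methylmagnesium bromide, C[Mg]Br; iodine, II
Why: Cu-catalysed anti-carbomagnesiation of the propargylic alkoxide puts Me on C2 and Mg on C3 in a five-membered chelate, and iodinolysis with retention gives only the Z isomer (I cis to CH2OH).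

**Step 2**
Reactants: 2 (Z)-3-iodo-2-methylprop-2-en-1-ol
Product: 3 (Z)-3-bromo-1-iodo-2-methylprop-1-ene
Conditions: PBr3, Et2O, 0 °C
Reagents that add atoms: phosphorus tribromide, BrP(Br)Br
Why: SN2 bromination of a primary allylic alcohol; the alkene geometry is untouched.

**Step 3**
Reactants: 4 3-methylpentane-2,4-dione; 3 (2 equiv)
Product: 5 (1Z,10Z)-1,11-diiodo-2,6,10-trimethylundeca-1,10-diene-5,7-dione
Conditions: LDA (2.1 equiv), THF, 0 °C, then 3 (1 equiv), −78 → 0 °C; LDA (1.1 equiv), then 3 (1 equiv), −78 → 0 °C (one pot)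
Reagents that add atoms: none
Why: Hauser dianion γ-alkylation run twice: the terminal carbanion is alkylated by the allylic bromide, and the second deprotonation occurs at the remaining methyl, leaving the central C–H for later radical generation.

**Step 4**
Reactants: 6 2,2-dimethoxypropane-1,3-diol
Product: 7 2,2-dimethoxypropanedial
Conditions: (COCl)2, DMSO, CH2Cl2, −78 °C; Et3N; used crude
Reagents that add atoms: none
Why: Swern oxidation; the dialdehyde cannot enolise because the ketal carbon is quaternary.

**Step 5**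
Reactants: 5 bis(vinyl iodide) diketone; 7 2,2-dimethoxypropanedial
Product: 8 (6Z,8S,10S,11Z)-8,10-dihydroxy-9,9-dimethoxy-2,6,12-trimethylcyclotetradeca-6,11-diene-1,3-dione (the carbinols are C7 and C9 of the target; the CH(Me) between the ketones is not a stereocentre)
Conditions: CrCl2, chiral oxazoline–sulfonamide ligand (Kishi type), Et3N, NiCl2·(2,9-dimethylphenanthroline) (cat.), THF/MeCN, rt, syringe-pump addition of 5 + 7 (final 4 mM)
Reagents that add atoms: none
Why: Ni/Cr Nozaki–Hiyama–Kishi alkenylation, first inter- then intramolecular (alkenyl–Cr(III) bonds add only to aldehydes and resist protonolysis by the β-diketone); Z geometry is retained and the chiral Cr complex sets both carbinols with the same sense, wrong-sense additions ending in the separable meso diol.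

**Step 6**
Reactants: 8 macrocyclic diol
Product: 9 (6Z,8S,10S,11Z)-8,10-bis(tert-butyldimethylsilyloxy)-9,9-dimethoxy-2,6,12-trimethylcyclotetradeca-6,11-diene-1,3-dione
Conditions: TBSCl, imidazole, DMAP (cat.), DMF, 40 °C
Reagents that add atoms: tert-butyldimethylsilyl chloride, CC(C)(C)[Si](C)(C)Cl
Why: Standard silylation; the silyl ethers direct the key step sterically and later allow C2/C14 to be acetylated separately from C7/C9.

**Step 7 (key step)**
Reactants: 9 bis-TBS macrocycle
Product: 10 (1S,5Z,7S,9S,10S)-7,9-bis(tert-butyldimethylsilyloxy)-8,8-dimethoxy-17,18,19-trinorbriara-5,11(20)-diene-2,14-dione (trans-fused bicyclo[8.4.0]; Me-15 β, H-10 α)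
Conditions: Mn(OAc)3·2H2O (2.2 equiv), Cu(OAc)2·H2O (1 equiv), degassed AcOH, 30 °C, 0.01 M
Reagents that add atoms: none
Why: Proposed new method: Mn(III) oxidises the 2-methyl-1,3-diketone to the C1 radical, which is C2-symmetric, so 6-endo addition to either equivalent Z-alkene gives the same C1–C10 bond; a chair transition state with the W-shaped dicarbonyl radical (C2 acyl pseudo-axial, methyl pseudo-equatorial) and the Z-alkene substituent C9 pseudo-axial gives the trans ring fusion with Me-15 cis to C9; allylic 1,3-strain holds H-9 in the alkene plane so the radical adds anti to the bulky ketal carbon C8 (OTBS outside), relaying C9 to C10 and C1; Cu(II) oxidises the tertiary C11 radical to the less substituted exocyclic alkene; the closest known chemistry is the Snider Mn(OAc)3/Cu(OAc)2 6-endo cyclisation of α-methyl β-dicarbonyls (acyl group axial) and transannular radical cyclisations of macrocycles.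

**Step 8**
Reactants: 10 2,14-dione
Product: 11 (1R,5Z,7S,9S,10S,14S)-7,9-bis(tert-butyldimethylsilyloxy)-14-hydroxy-8,8-dimethoxy-17,18,19-trinorbriara-5,11(20)-dien-2-one (14α-OH, axial, trans to Me-15)
Conditions: L-Selectride (1.1 equiv), THF, −78 °C
Reagents that add atoms: none
Why: Bulky-hydride reduction; the cyclohexanone reacts in preference to the ten-membered-ring ketone (medium-ring ketones resist rehybridisation), and equatorial attack gives the axial alcohol as in 4,4-dimethyl-3-keto steroids.

**Step 9**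
Reactants: 11 14-hydroxy-2-ketone
Product: 12 (1S,2S,5Z,7S,9S,10S,14S)-7,9-bis(tert-butyldimethylsilyloxy)-8,8-dimethoxy-17,18,19-trinorbriara-5,11(20)-diene-2,14-diol
Conditions: Me4NBH(OAc)3, MeCN/AcOH, −30 °C
Reagents that add atoms: none
Why: Evans–Saksena directed reduction: hydride is delivered intramolecularly from the C14 alkoxyborohydride through a chair transition state with C3 pseudo-equatorial, giving the 1,3-anti diol, which is the 2β (2S) alcohol.

**Step 10**
Reactants: 12 2,14-diol
Product: 13 (1S,2S,5Z,7S,9S,10S,14S)-2,14-diacetoxy-7,9-bis(tert-butyldimethylsilyloxy)-8,8-dimethoxy-17,18,19-trinorbriara-5,11(20)-diene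
Conditions: Ac2O, DMAP, Et3N, CH2Cl2, rt
Reagents that add atoms: acetic anhydride, CC(=O)OC(C)=O
Why: DMAP-catalysed acetylation of the two free secondary alcohols; C7 and C9 stay silylated.

**Step 11**
Reactants: 13 diacetate
Product: 14 (1S,2S,5Z,7S,9S,10S,14S)-2,14-diacetoxy-7,9-dihydroxy-17,18,19-trinorbriara-5,11(20)-dien-8-one
Conditions: 48% aq. HF, MeCN, 0 °C → rt
Reagents that add atoms: water, O
Why: Aqueous HF removes both TBS ethers and hydrolyses the ketose-type dimethyl ketal to the C8 ketone; acetates and both alkenes tolerate these conditions.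

**Step 12**
Reactants: 14 dihydroxy ketone; 15 2-bromopropanoyl bromide (racemic)
Product: 16 (1S,2S,5Z,7S,9S,10S,14S)-2,14-diacetoxy-7-(2-bromopropanoyloxy)-9-hydroxy-17,18,19-trinorbriara-5,11(20)-dien-8-one (mixture at CHBr)
Conditions: pyridine, CH2Cl2, −78 → −40 °C
Reagents that add atoms: none
Why: Chemoselective acylation of the less hindered allylic C7–OH (C9–OH is shielded by C10 and the quaternary C1); the CHBr configuration is erased in step 15.

**Step 13**
Reactants: 16 C7 bromopropionate
Product: 17 (1S,2S,5Z,7S,9S,10S,14S)-2,9,14-triacetoxy-7-(2-bromopropanoyloxy)-17,18,19-trinorbriara-5,11(20)-dien-8-one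
Conditions: Ac2O, Sc(OTf)3 (cat.), MeCN, −20 °C
Reagents that add atoms: acetic anhydride, CC(=O)OC(C)=O
Why: Lewis-acid-catalysed acetylation of the hindered C9–OH under non-basic conditions, which avoids enolisation at the acidic C7–H.

**Step 14**
Reactants: 17 triacetate
Product: 18 (1S,2S,5Z,7S,9S,10S,11R,14S)-2,9,14-triacetoxy-7-(2-bromopropanoyloxy)-11,20-epoxy-17,18,19-trinorbriar-5-en-8-one
Conditions: mCPBA (1.1 equiv), NaHCO3, CH2Cl2, 0 °C
Reagents that add atoms: m-chloroperoxybenzoic acid, OOC(=O)c1cccc(Cl)c1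
Why: Prilezhaev epoxidation; C5=C6 is deactivated by the allylic acyloxy group and the adjacent ketone, so the 1,1-disubstituted C11=C20 reacts, and the peracid approaches from the equatorial α-face because the β-face is blocked 1,3-diaxially by Me-15 (gives 11R).

**Step 15**
Reactants: 18 epoxy bromo ester
Product: 19 Junceellolide K, (1S,2S,5Z,7S,8S,9S,10S,11R,14S,17R)-2,9,14-triacetoxy-11,20-epoxy-8-hydroxybriar-5-en-19,7-olide
Conditions: SmI2 (2.2 equiv, added dropwise), THF, −78 °C; aq. NH4Cl
Reagents that add atoms: none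
Why: SmI2-promoted intramolecular Reformatsky reaction: the Sm(III) enolate adds to the C8 ketone through a Sm-chelated transition state with C6 anti to C9 about C7–C8 (trans-fused lactone, 8α-OH) and the enolate methyl turned away from C9 (Me-18 cis to OH, 17R, also the thermodynamic epimer).

## Compound list

1 | prop-2-yn-1-ol | C#CCO | starting material
2 | (Z)-3-iodo-2-methylprop-2-en-1-ol | I/C=C(C)\CO | intermediate
3 | (Z)-3-bromo-1-iodo-2-methylprop-1-ene | I/C=C(C)\CBr | intermediate
4 | 3-methylpentane-2,4-dione | CC(=O)C(C)C(C)=O | starting material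
5 | (1Z,10Z)-1,11-diiodo-2,6,10-trimethylundeca-1,10-diene-5,7-dione | I/C=C(C)\CCC(=O)C(C)C(=O)CC/C(C)=C\I | intermediate
6 | 2,2-dimethoxypropane-1,3-diol (dihydroxyacetone, ketone protected as dimethyl ketal) | OCC(OC)(OC)CO | starting material
7 | 2,2-dimethoxypropanedial | O=CC(OC)(OC)C=O | intermediate
8 | (6Z,8S,10S,11Z)-8,10-dihydroxy-9,9-dimethoxy-2,6,12-trimethylcyclotetradeca-6,11-diene-1,3-dione | O=C1CC/C(C)=C\[C@H](O)C(OC)(OC)[C@@H](O)/C=C(C)\CCC(=O)C1C | intermediate
9 | bis-TBS ether of 8 | O=C1CC/C(C)=C\[C@H](O[Si](C)(C)C(C)(C)C)C(OC)(OC)[C@@H](O[Si](C)(C)C(C)(C)C)/C=C(C)\CCC(=O)C1C | intermediate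
10 | (1S,5Z,7S,9S,10S)-7,9-bis(TBSO)-8,8-dimethoxy-17,18,19-trinorbriara-5,11(20)-diene-2,14-dione | O=C1CC/C(C)=C\[C@H](O[Si](C)(C)C(C)(C)C)C(OC)(OC)[C@@H](O[Si](C)(C)C(C)(C)C)[C@H]2C(=C)CCC(=O)[C@]12C | intermediate
11 | (1R,5Z,7S,9S,10S,14S)-14-hydroxy-2-ketone | O=C1CC/C(C)=C\[C@H](O[Si](C)(C)C(C)(C)C)C(OC)(OC)[C@@H](O[Si](C)(C)C(C)(C)C)[C@H]2C(=C)CC[C@H](O)[C@]12C | intermediate
12 | (1S,2S,5Z,7S,9S,10S,14S)-2,14-diol | O[C@H]1CC/C(C)=C\[C@H](O[Si](C)(C)C(C)(C)C)C(OC)(OC)[C@@H](O[Si](C)(C)C(C)(C)C)[C@H]2C(=C)CC[C@H](O)[C@]12C | intermediate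
13 | 2,14-diacetate of 12 | CC(=O)O[C@H]1CC/C(C)=C\[C@H](O[Si](C)(C)C(C)(C)C)C(OC)(OC)[C@@H](O[Si](C)(C)C(C)(C)C)[C@H]2C(=C)CC[C@H](OC(C)=O)[C@]12C | intermediate
14 | (1S,2S,5Z,7S,9S,10S,14S)-2,14-diacetoxy-7,9-dihydroxy-17,18,19-trinorbriara-5,11(20)-dien-8-one | CC(=O)O[C@H]1CC/C(C)=C\[C@H](O)C(=O)[C@@H](O)[C@H]2C(=C)CC[C@H](OC(C)=O)[C@]12C | intermediate
15 | 2-bromopropanoyl bromide (racemic) | CC(Br)C(=O)Br | starting material
16 | 7-O-(2-bromopropanoyl) derivative of 14 | CC(=O)O[C@H]1CC/C(C)=C\[C@H](OC(=O)C(C)Br)C(=O)[C@@H](O)[C@H]2C(=C)CC[C@H](OC(C)=O)[C@]12C | intermediate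
17 | 9-acetate of 16 | CC(=O)O[C@H]1CC/C(C)=C\[C@H](OC(=O)C(C)Br)C(=O)[C@@H](OC(C)=O)[C@H]2C(=C)CC[C@H](OC(C)=O)[C@]12C | intermediate
18 | (11R)-11,20-epoxide of 17 | CC(=O)O[C@H]1CC/C(C)=C\[C@H](OC(=O)C(C)Br)C(=O)[C@@H](OC(C)=O)[C@H]2[C@]3(CC[C@H](OC(C)=O)[C@]12C)CO3 | intermediate
19 | Junceellolide K | CC(=O)O[C@H]1CC/C(C)=C\[C@@H]2OC(=O)[C@H](C)[C@@]2(O)[C@@H](OC(C)=O)[C@H]2[C@]3(CC[C@H](OC(C)=O)[C@]12C)CO3 | target

## Summary

Total steps: 15. Longest linear sequence: 14 (steps 1–3 and 5–15; step 4 is a one-step branch).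

Steps most likely to fail:

1. **Step 7 (transannular Mn(III)/Cu(II) cyclisation).** Risks are the wrong ring-fusion or C9/C10 diastereomer, and endocyclic alkene isomers from the Cu(II) oxidation. Fallback: run the same 6-endo oxidative cyclisation on an open-chain 2-methyl-1,3-diketone carrying only the C9-silyloxy arm, so the cyclohexane is made first. Then close the ten-membered ring afterwards by intramolecular NHK at C6–C7.
2. **Step 5 (two-component double asymmetric NHK macrocyclisation).** Risks are oligomerisation, Cr sequestration by the β-diketone and insufficient enantiocontrol at high dilution. Fallback: reverse the order of bond formation. Couple the TBS ether of 2 with 7 by intermolecular two-directional asymmetric NHK, convert the termini to allylic bromides, and close the 14-membered ring by double dianion alkylation of 4.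
3. **Step 14 (chemoselective epoxidation).** The risk is competing epoxidation of C5=C6.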